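**Plan**

- Retrosynthesis cuts, in this order: the ester C–O bond; the aryl–CH2 bond of the 4-benzyl group (aryl Grignard on a lactol carbon, benzylic OH removed later); the oxolane bonds O1–C2 and C4–C5, leaving a cyclopropane C2–C3–C4 plus formaldehyde (O1, C5); then the cyclopropane bonds C2–C4 and C3–C4 (a cinnamaldehyde plus bromomalonate).
- Forward: the cyclopropane is made first, then a γ-lactone fused to it (C3–CH2–O–C(=O)–C4), then the oxolane by ring expansion of the three-membered ring by two atoms (key step), then Krapcho, DIBAL-H, ArMgBr, esterification, deoxygenation and debenzylation.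
- Feature used: oxolane C2 is benzylic to an electron-rich 4-oxy-3-methoxyphenyl ring, and C4 bears a carbon (the later ArCH2) that can stand at the carboxyl level beside a second, removable ester. The C2–C4 bond of the cyclopropane is therefore a donor–acceptor bond that ionises and takes up CH2=O.
- Stereochemistry: C3 from the (R)-diphenylprolinol silyl ether catalyst; C4 from the cis fusion of the lactone (3,4-cis); C2 from exo (2,3-trans) ring closure in the key step; the acyl centre from (R)-2-methylbutanoic acid.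

Key step: step 4

Assumption: 11 (anomers) and 14, 16 (epimers at the ArCH(OH) carbon) are carried as mixtures at a centre that is absent from the target; their SMILES leave it open.

**Step 1**
Reactants: 1 coniferaldehyde, (E)-3-(4-hydroxy-3-methoxyphenyl)prop-2-enal
Product: 2 (E)-3-[4-(benzyloxy)-3-methoxyphenyl]prop-2-enal
Conditions: BnBr, K2CO3, DMF, 25 °C
Reagents that add atoms: benzyl bromide, BrCc1ccccc1
Why: Williamson ether synthesis on the phenoxide; the enal and its E geometry are unaffected.

**Step 2**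
Reactants: 2 (E)-3-[4-(benzyloxy)-3-methoxyphenyl]prop-2-enal; 3 diethyl bromomalonate
Product: 4 diethyl (2S,3R)-3-[4-(benzyloxy)-3-methoxyphenyl]-2-formylcyclopropane-1,1-dicarboxylate (formyl trans to aryl)
Conditions: (R)-α,α-diphenylprolinol trimethylsilyl ether (10 mol%), 2,6-lutidine, CH2Cl2, 0 °C → 25 °C
Reagents that add atoms: none
Why: Aminocatalytic Michael-initiated ring closure (iminium, then enamine): the bromomalonate anion adds to the β-carbon of the iminium ion of 2 on the face not shielded by the diphenyl(silyloxy)methyl group and the enamine displaces bromide (3-exo-tet), which sets C2 and C3 trans (from the E-alkene) in the absolute sense fixed by the (R)-catalyst.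

**Step 3**
Reactants: 4 diethyl (2S,3R)-3-[4-(benzyloxy)-3-methoxyphenyl]-2-formylcyclopropane-1,1-dicarboxylate
Product: 6 ethyl (1R,5S,6R)-6-[4-(benzyloxy)-3-methoxyphenyl]-2-oxo-3-oxabicyclo[3.1.0]hexane-1-carboxylate (aryl exo), via hydroxymethyl diester 5 (not isolated)
Conditions: NaBH4, EtOH, 0 °C → 25 °C
Reagents that add atoms: none
Why: Chemoselective borohydride reduction of the aldehyde; the alkoxide of 5 lactonises (5-exo-trig) onto the ester cis to it, the only one in reach, which makes C1 a defined stereocentre while C5 and C6 are untouched.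

**Step 4**
Reactants: 6 ethyl (1R,5S,6R)-6-[4-(benzyloxy)-3-methoxyphenyl]-2-oxo-3-oxabicyclo[3.1.0]hexane-1-carboxylate; 7 paraformaldehyde (source of formaldehyde)
Product: 9 ethyl (1S,5S,6R)-6-[4-(benzyloxy)-3-methoxyphenyl]-2-oxo-3,7-dioxabicyclo[3.3.0]octane-1-carboxylate (cis-fused, aryl exo), via ring-opened benzylic zwitterion 8 (not isolated)
Conditions: (CH2O)n (3 equiv), Sc(OTf)3 (10 mol%), 4 Å MS, CH2Cl2, 25 °C
Reagents that add atoms: none
Why: Sc(OTf)3 chelates the lactone and ester carbonyls on C1 of 6 and heterolyses the C1–C6 cyclopropane bond, C6 being benzylic to the 4-benzyloxy-3-methoxyphenyl donor, to give zwitterion 8; its enolate carbon adds to Lewis-acid-bound formaldehyde and the new alkoxide closes on the cation, so that O and CH2 are inserted into the three-membered ring and the oxolane results. The closest known reaction type is the Lewis-acid-catalysed formal (3+2) cycloaddition of 2-arylcyclopropane-1,1-dicarboxylates with aldehydes to tetrahydrofurans. The oxolane is closed in a 5-exo-trig manner by oxygen attack on the trigonal benzylic cation, after the intermolecular C–C bond has formed. The new quaternary centre C1 is controlled by the retained centre C5 (from step 2): only the aldolate on the face syn to the cationic arm can close, a trans-fused 3,7-dioxabicyclo[3.3.0]octane being too strained, and the other adds reversibly. The new centre C6 is set in the ring closure, where the aryl group eclipses the small bridgehead hydrogen instead of the lactone CH2 (allylic-strain control) and so ends exo, trans to that CH2. The step needs regioselective cleavage of the donor–acceptor bond, which the electron-rich aryl ring opposite the geminal dicarbonyl group secures, and capture of 8 faster than proton loss or Friedel–Crafts alkylation, which an excess of dry formaldehyde at moderate temperature should secure.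

**Step 5**
Reactants: 9 ethyl (1S,5S,6R)-6-[4-(benzyloxy)-3-methoxyphenyl]-2-oxo-3,7-dioxabicyclo[3.3.0]octane-1-carboxylate
Product: 10 (1S,5S,6R)-6-[4-(benzyloxy)-3-methoxyphenyl]-3,7-dioxabicyclo[3.3.0]octan-2-one
Conditions: LiCl, H2O, DMSO, 140 °C
Reagents that add atoms: none
Why: Krapcho dealkoxycarbonylation of the malonate-type ester; protonation of the bridgehead lactone enolate can only give the cis-fused bicycle, so C1–H comes out cis to C5–H and the side-chain carbons on the later oxolane C3 and C4 stay cis.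

**Step 6**
Reactants: 10 (1S,5S,6R)-6-[4-(benzyloxy)-3-methoxyphenyl]-3,7-dioxabicyclo[3.3.0]octan-2-one
Product: 11 (1S,5S,6R)-6-[4-(benzyloxy)-3-methoxyphenyl]-3,7-dioxabicyclo[3.3.0]octan-2-ol (anomeric mixture)
Conditions: DIBAL-H (1.1 equiv), CH2Cl2, −78 °C
Reagents that add atoms: none
Why: Partial reduction of a γ-lactone by DIBAL-H, the tetrahedral aluminium hemiacetal being stable at −78 °C; no stereocentre of the target is touched.

**Step 7**
Reactants: 11 (1S,5S,6R)-6-[4-(benzyloxy)-3-methoxyphenyl]-3,7-dioxabicyclo[3.3.0]octan-2-ol; 12 1-(benzyloxy)-4-bromo-2-methoxybenzene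
Product: 14 {(2R,3S,4S)-2-[4-(benzyloxy)-3-methoxyphenyl]-4-{[4-(benzyloxy)-3-methoxyphenyl](hydroxy)methyl}oxolan-3-yl}methanol (carbinol epimers), via arylmagnesium bromide 13 (not isolated)
Conditions: 12, Mg, THF, 40 °C; then 11 (3 equiv of 13), THF, 0 °C → 25 °C; aq. NH4Cl
Reagents that add atoms: none
Why: Grignard addition to the hydroxy-aldehyde form of the lactol (one equivalent of 13 is spent on the lactol OH), a reaction type well established for furofuran lactols; addition is faster than enolisation of the aldehyde, so C4 keeps its configuration, and the new carbinol centre is removed in step 9.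

**Step 8**
Reactants: 14 {(2R,3S,4S)-2-[4-(benzyloxy)-3-methoxyphenyl]-4-{[4-(benzyloxy)-3-methoxyphenyl](hydroxy)methyl}oxolan-3-yl}methanol; 15 (R)-2-methylbutanoic acid
Product: 16 {(2R,3S,4S)-2-[4-(benzyloxy)-3-methoxyphenyl]-4-{[4-(benzyloxy)-3-methoxyphenyl](hydroxy)methyl}oxolan-3-yl}methyl (2R)-2-methylbutanoate
Conditions: EDC·HCl, DMAP (0.1 equiv), CH2Cl2, 0 °C
Reagents that add atoms: none
Why: Steglich-type carbodiimide esterification: the unhindered primary alcohol reacts ahead of the hindered secondary benzylic one, the α-stereocentre of 15 has no path to racemisation here, and the ester also keeps the CH2O group from closing a furofuran ring in step 9.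

**Step 9**
Reactants: 16 {(2R,3S,4S)-2-[4-(benzyloxy)-3-methoxyphenyl]-4-{[4-(benzyloxy)-3-methoxyphenyl](hydroxy)methyl}oxolan-3-yl}methyl (2R)-2-methylbutanoate
Product: 17 [(2R,3S,4S)-2-[4-(benzyloxy)-3-methoxyphenyl]-4-{[4-(benzyloxy)-3-methoxyphenyl]methyl}oxolan-3-yl]methyl (2R)-2-methylbutanoate
Conditions: Et3SiH (3 equiv), BF3·OEt2, CH2Cl2, −78 °C
Reagents that add atoms: none
Why: Ionic hydrogenation (Et3SiH/BF3 reductive deoxygenation): the secondary benzylic alcohol ionises to a 4-alkoxybenzyl cation that takes hydride from the silane, while the cyclic benzylic ether should stay closed at −78 °C and the C2 aryl group, trans to the C4 side chain, cannot reach the cation; no ring stereocentre is involved.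

**Step 10**
Reactants: 17 [(2R,3S,4S)-2-[4-(benzyloxy)-3-methoxyphenyl]-4-{[4-(benzyloxy)-3-methoxyphenyl]methyl}oxolan-3-yl]methyl (2R)-2-methylbutanoate
Product: 18 [(2R,3S,4S)-2-(4-hydroxy-3-methoxyphenyl)-4-[(4-hydroxy-3-methoxyphenyl)methyl]oxolan-3-yl]methyl (2R)-2-methylbutanoate
Conditions: H2 (1 atm), 10% Pd/C, EtOAc, 25 °C
Reagents that add atoms: none
Why: Catalytic hydrogenolysis of the two aryl benzyl ethers, which should be much faster than cleavage of the aliphatic ester or of the oxolane C2–O bond in a neutral aprotic solvent if the reaction is stopped at full debenzylation.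

**Compound list**

1 | coniferaldehyde, (E)-3-(4-hydroxy-3-methoxyphenyl)prop-2-enal | O=C/C=C/c1ccc(O)c(OC)c1 | starting material
2 | (E)-3-[4-(benzyloxy)-3-methoxyphenyl]prop-2-enal | O=C/C=C/c1ccc(OCc2ccccc2)c(OC)c1 | intermediate
3 | diethyl bromomalonate | CCOC(=O)C(Br)C(=O)OCC | starting material
4 | diethyl (2S,3R)-3-[4-(benzyloxy)-3-methoxyphenyl]-2-formylcyclopropane-1,1-dicarboxylate | CCOC(=O)C1(C(=O)OCC)[C@@H](C=O)[C@@H]1c2ccc(OCc3ccccc3)c(OC)c2 | intermediate
5 | diethyl (2S,3R)-3-[4-(benzyloxy)-3-methoxyphenyl]-2-(hydroxymethyl)cyclopropane-1,1-dicarboxylate | CCOC(=O)C1(C(=O)OCC)[C@@H](CO)[C@@H]1c2ccc(OCc3ccccc3)c(OC)c2 | intermediate (not isolated)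
6 | ethyl (1R,5S,6R)-6-[4-(benzyloxy)-3-methoxyphenyl]-2-oxo-3-oxabicyclo[3.1.0]hexane-1-carboxylate | CCOC(=O)[C@]12C(=O)OC[C@H]1[C@@H]2c3ccc(OCc4ccccc4)c(OC)c3 | intermediate
7 | paraformaldehyde (as formaldehyde) | C=O | starting material
8 | ring-opened zwitterion (lactone enolate / 4-benzyloxy-3-methoxybenzyl cation), Lewis-acid bound | CCOC(=O)C1=C([O-])OC[C@H]1[CH+]c2ccc(OCc3ccccc3)c(OC)c2 | intermediate (not isolated)
9 | ethyl (1S,5S,6R)-6-[4-(benzyloxy)-3-methoxyphenyl]-2-oxo-3,7-dioxabicyclo[3.3.0]octane-1-carboxylate | O=C1OC[C@@H]2[C@@]1(C(=O)OCC)CO[C@H]2c3ccc(OCc4ccccc4)c(OC)c3 | intermediate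
10 | (1S,5S,6R)-6-[4-(benzyloxy)-3-methoxyphenyl]-3,7-dioxabicyclo[3.3.0]octan-2-one | O=C1OC[C@@H]2[C@H]1CO[C@H]2c3ccc(OCc4ccccc4)c(OC)c3 | intermediate
11 | (1S,5S,6R)-6-[4-(benzyloxy)-3-methoxyphenyl]-3,7-dioxabicyclo[3.3.0]octan-2-ol (anomers) | OC1OC[C@@H]2[C@H]1CO[C@H]2c3ccc(OCc4ccccc4)c(OC)c3 | intermediate
12 | 1-(benzyloxy)-4-bromo-2-methoxybenzene | COc1cc(Br)ccc1OCc1ccccc1 | starting material
13 | [4-(benzyloxy)-3-methoxyphenyl]magnesium bromide | COc1cc([Mg]Br)ccc1OCc1ccccc1 | intermediate (not isolated)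
14 | {(2R,3S,4S)-2-[4-(benzyloxy)-3-methoxyphenyl]-4-{[4-(benzyloxy)-3-methoxyphenyl](hydroxy)methyl}oxolan-3-yl}methanol (carbinol epimers) | OC[C@@H]1[C@H](C(O)c2ccc(OCc3ccccc3)c(OC)c2)CO[C@H]1c1ccc(OCc2ccccc2)c(OC)c1 | intermediate
15 | (R)-2-methylbutanoic acid | CC[C@@H](C)C(=O)O | starting material
16 | {(2R,3S,4S)-2-[4-(benzyloxy)-3-methoxyphenyl]-4-{[4-(benzyloxy)-3-methoxyphenyl](hydroxy)methyl}oxolan-3-yl}methyl (2R)-2-methylbutanoate (carbinol epimers) | CC[C@@H](C)C(=O)OC[C@@H]1[C@H](C(O)c2ccc(OCc3ccccc3)c(OC)c2)CO[C@H]1c1ccc(OCc2ccccc2)c(OC)c1 | intermediate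
17 | [(2R,3S,4S)-2-[4-(benzyloxy)-3-methoxyphenyl]-4-{[4-(benzyloxy)-3-methoxyphenyl]methyl}oxolan-3-yl]methyl (2R)-2-methylbutanoate | CC[C@@H](C)C(=O)OC[C@@H]1[C@H](Cc2ccc(OCc3ccccc3)c(OC)c2)CO[C@H]1c1ccc(OCc2ccccc2)c(OC)c1 | intermediate
18 | [(2R,3S,4S)-2-(4-hydroxy-3-methoxyphenyl)-4-[(4-hydroxy-3-methoxyphenyl)methyl]oxolan-3-yl]methyl (2R)-2-methylbutanoate | CC[C@@H](C)C(=O)OC[C@@H]1[C@H](Cc2ccc(O)c(OC)c2)CO[C@H]1c1ccc(O)c(OC)c1 | target

**Count**

Total step count: 10. Longest linear sequence: 10 steps (1 → 18); 3, 7, 12 and 15 are purchased.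

**Steps most likely to fail**

Step 4. Formaldehyde is a weak partner, so capture of the ring-opened zwitterion may be too slow. That would leave time for proton loss to a styrene, for Friedel–Crafts oligomerisation through the benzylic cation, or for ring closure on the endo face. The fallback sets out from 6 and returns at 10. DIBAL-H (1 equiv, CH2Cl2, −78 °C) should reduce the strained lactone carbonyl of 6 ahead of the ester to the lactol ethyl (1S,5S,6R)-6-[4-(benzyloxy)-3-methoxyphenyl]-2-hydroxy-3-oxabicyclo[3.1.0]hexane-1-carboxylate F1. Its open hydroxy-aldehyde form is a 1-formylcyclopropane-1-carboxylate with an aryl donor and should undergo a Cloke–Wilson rearrangement (Sc(OTf)3 cat., CH2Cl2, 25 °C), the formyl oxygen closing on the benzylic cation, to give the 2,3-trans compound ethyl (2R,3S)-2-[4-(benzyloxy)-3-methoxyphenyl]-3-(hydroxymethyl)-2,3-dihydrofuran-4-carboxylate F2. Hydrogenation of the β-alkoxyacrylate (H2, Rh/Al2O3, EtOAc) should give ethyl (4S,5R)-5-[4-(benzyloxy)-3-methoxyphenyl]-4-(hydroxymethyl)oxolane-3-carboxylate F3 as a mixture at C3. DBU in toluene at 80 °C should then epimerise that centre and lactonise the cis isomer to 10.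

Step 9. The Lewis acid may also ionise the ring C2–O bond, leading to ring opening followed by hydride capture or Friedel–Crafts closure to an aryltetralin, or the benzylic cation may lose a proton to a styrene. The fallback sets out from 16 and returns at 17 by a radical Barton–McCombie deoxygenation that involves no cation. PhOC(S)Cl, pyridine and DMAP in CH2Cl2 should give {(2R,3S,4S)-2-[4-(benzyloxy)-3-methoxyphenyl]-4-{[4-(benzyloxy)-3-methoxyphenyl](phenoxycarbonothioyloxy)methyl}oxolan-3-yl}methyl (2R)-2-methylbutanoate F4, and Bu3SnH with AIBN in toluene at 80 °C should reduce it to 17.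

Step 10. Hydrogenolysis may go on to the benzylic C2–O bond of the oxolane once the benzyl ethers are gone, opening the ring. The fallback sets out from 17 and reaches 18 directly by Lewis-acid debenzylation with a cation scavenger (BCl3, pentamethylbenzene, CH2Cl2, −78 °C), which uses no hydrogen and makes no new compound (F0).

**Further compounds**

F1 | step 4 | ethyl (1S,5S,6R)-6-[4-(benzyloxy)-3-methoxyphenyl]-2-hydroxy-3-oxabicyclo[3.1.0]hexane-1-carboxylate | CCOC(=O)[C@]12C(O)OC[C@H]1[C@@H]2c3ccc(OCc4ccccc4)c(OC)c3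
F2 | step 4 | ethyl (2R,3S)-2-[4-(benzyloxy)-3-methoxyphenyl]-3-(hydroxymethyl)-2,3-dihydrofuran-4-carboxylate | CCOC(=O)C1=CO[C@@H](c2ccc(OCc3ccccc3)c(OC)c2)[C@@H]1CO
F3 | step 4 | ethyl (4S,5R)-5-[4-(benzyloxy)-3-methoxyphenyl]-4-(hydroxymethyl)oxolane-3-carboxylate | CCOC(=O)C1CO[C@@H](c2ccc(OCc3ccccc3)c(OC)c2)[C@@H]1CO
F4 | step 9 | {(2R,3S,4S)-2-[4-(benzyloxy)-3-methoxyphenyl]-4-{[4-(benzyloxy)-3-methoxyphenyl](phenoxycarbonothioyloxy)methyl}oxolan-3-yl}methyl (2R)-2-methylbutanoate | CC[C@@H](C)C(=O)OC[C@@H]1[C@H](C(OC(=S)Oc2ccccc2)c2ccc(OCc3ccccc3)c(OC)c2)CO[C@H]1c1ccc(OCc2ccccc2)c(OC)c1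
F0 | step 10 | none | none
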